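## Structural features

The target is an oxolane (O1, C2–C5) that carries a guaiacyl ring (ring A) on C2, an acyloxymethyl group on C3 and a guaiacylmethyl group (ring B) on C4. C5 is an unsubstituted CH2 next to O1, and the C3 CH2O group is esterified by (E)-p-coumaric acid. The three stereocentres C2, C3 and C4 are contiguous, (2S,3S,4R): the ring A aryl group and the C3 arm are cis, and the C3 and C4 arms are trans. The 2,3-cis arrangement is the less stable one. The fragile elements are the C2–O1 bond (a benzylic ether para to a phenol, which ionises under acid and would then drift to the 2,3-trans series), the three free phenols (competing nucleophiles, air-sensitive as phenoxides) and the cinnamate (transesterification, conjugate addition, E/Z isomerisation). The real difficulty is therefore the relative configuration of the trisubstituted ring, above all keeping C2 cis to C3 while C4 is set trans, and not the carbon skeleton. The key step uses two features: C5 is a lone CH2 between O1 and C4, so it can come from formaldehyde, and the exocyclic benzylic carbon on C4 is para to the ring B oxygen, so it can hold the cation left when a styrene closes onto an O1=C5 oxocarbenium ion. Hydride then turns that cation into the benzyl CH2. The ester is best attached last, because the C3 CH2OH is the only aliphatic hydroxyl of the deprotected core.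

## Logic of the disconnections

**17 to 15 and 16.** The bond cut is the one between the C3 CH2 carbon and the ester oxygen. This keeps the conjugated acyl unit out of all earlier chemistry and leaves a core, 15, whose single aliphatic hydroxyl is primary. The forward step must form this C–O bond by activating the alcohol and not the acid, so that the carboxyl group of 16 reacts in preference to the three phenols. It must also run without acid, because C2 of 15 is a p-hydroxybenzylic ether.

**15 to 14.** Three oxygen–protecting-group bonds are cut: the aryl pivalate on ring A, the primary pivalate on the C3 arm and the silyl ether on ring B. The groups are not interchangeable, because ring A must be electron-poor and ring B electron-rich in the ring-forming step. The forward step should remove all three in one basic operation, which is why the silyl group is tert-butyldimethylsilyl (cleaved by alkoxide at an aryl oxygen) and not a bulkier one.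

**14 to 11 and 12 (through 13).** The O1–C5 and C4–C5 bonds are cut and the ring B benzylic CH2 is taken back to an alkene carbon; C5 becomes 12. This strategic cut removes the ring and the C4 stereocentre and leaves an acyclic alcohol whose two stereocentres are those of C2 and C3. The forward step must:
- form the oxocarbenium ion at O1 without protic acid (hence 13, made in the flask);
- close the five-membered and not the six-membered ring;
- bring C5 to the alkene face anti to the C3 arm;
- keep the C2–O1 bond from ionising;
- deliver hydride only after the C–C bond exists.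

**11 to 8 and 10.** The (E)-C=C bond between C4 and the benzylic carbon is cut in the sense of a cross-metathesis. Ring B then enters as a simple vinyl arene and the stereodiad stays untouched in a terminal alkene. The forward step must be E-selective, must favour the cross product over the homodimer of 10, and must not move the double bond towards the allylic stereocentre.

**10 to 9.** The O–Si bond is cut. The silyl group is a donor that survives the Lewis acid and leaves with base. The forward step is a routine silylation of a polymerisation-prone vinyl phenol, so it is run cold.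

**8 to 7.** The primary O–acyl bond is cut. The pivalate differentiates the two hydroxyls so that only the benzylic one can form the oxocarbenium ion, and it leaves together with the ring A pivalate. The forward acylation must select the primary over the hindered secondary benzylic hydroxyl.

**7 to 2 and 5 (through 6).** The C2–C3 bond is cut and the C3 CH2–O bond is traced back to a C–B bond. Both stereocentres then come from one allylboration of an aromatic aldehyde by a symmetrical bis-allylboronate, and the second boron supplies the oxygen of the future ester. The forward step needs the Z geometry of 5 (syn, later 2,3-cis), a chiral Brønsted acid for the absolute sense, and a C–B oxidation that spares the aryl ester.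

**5 to 3 and 4.** Two C–B bonds are cut. The forward step must give 1,4- and not 1,2-addition and the Z alkene.

**2 to 1.** The aryl O–acyl bond is cut. The ester makes the aldehyde more electrophilic for the allylboration and later protects C2. The forward step is a simple phenol acylation.

## Other disconnections considered

**Alternative 1:** The cut is at the C4–benzylic carbon bond and the C3–CH2O bond, both made in one pot on the butenolide A1, (5R)-5-(menthyloxy)furan-2(5H)-one. The lithium derivative of the dithiane A2 would add to C4 anti to the menthyloxy group, and the lactone enolate would be alkylated at C3 by benzyl chloromethyl ether anti to the new C4 substituent, giving the all-trans lactone A3.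
- In its favour: two C–C bonds and the 3,4-trans relationship arise in one operation, the absolute configuration comes from an auxiliary whose adducts can be purified by crystallisation, and every reaction type is established. On the certainty of the 3,4-trans outcome and on precedent for the key step, this alternative is the better of the two.
- Against it here: in A3, C2 is a lactone carbonyl and C5 an acetal carbon, so the ring A aryl group is still missing and both ring termini are at the wrong oxidation level. The later operations would be aryl introduction at C2 only, reduction of C5 to CH2, desulfurisation (Raney Ni), removal of menthol and of the benzyl ethers, and setting C2 cis to C3. These would take several times the two steps that follow the key step in the chosen plan, and C2, the hardest centre of this target, would still be open.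
- Comparison: the mechanism is anionic and so avoids the cationic hazards of the chosen key step, although closure or reduction at C2 would later pass through a benzylic cation anyway. On structural fit and step economy the chosen plan is better, because its key step delivers C5 and the ring B benzyl group at their final oxidation levels.

**Alternative 2:** The cut is at the C3–CH2 bond; the C3 arm would come from CH2I2. Et2Zn/CH2I2 (Simmons–Smith conditions) would cyclopropanate the C2=C3 enol ether of the dihydrofuran A4 on the face opposite the C4 benzyl group and give the 2-oxabicyclo[3.1.0]hexane A5. The C2–CH2 bond of the cyclopropane would then be opened by a heteroatom electrophile and the C2 oxocarbenium ion reduced.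
- In its favour: enol ethers are excellent Simmons–Smith substrates and the adjacent C4 substituent should direct well. The sequence sets C3 trans to C4 and then, by hydride delivery anti to the new C3 arm, C2 cis to C3, which is the pattern of the target. In the origin of the 2,3-cis relationship this alternative is the equal of the chosen plan, and it needs no chiral catalyst at that stage.
- Against it here: the new carbon arrives as a hydrocarbon CH2 and must still be oxidised to CH2O through a ring opening whose regiochemistry (exocyclic C2–CH2 bond against the ring-fusion bond) is not assured. A4 is an acid-sensitive enol ether whose stereocentre needs its own asymmetric synthesis. With a silyloxy group on ring A, C2 of the products ionises easily, so the cis product is at risk under the Lewis acid of the reduction.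
- Comparison: it builds the C3 arm last instead of C4 and C5. It pairs a reliable carbenoid addition with a cationic opening of uncertain selectivity, whereas the chosen plan concentrates its risk in one cationic step. With about four operations after the key step and a longer preparation of A4, it should be two to four steps longer.

**Alternative 3:** The cut is at the C2–C3 bond and the O1–C5 acyl bond. The aldehyde A6 and the 2-(alkoxycarbonyl)allylboronate A7 (CH2OSi cis to CH2B) would react through a chair transition state, and the borate would close onto the ester to give the cis α-methylene lactone A8.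
- In its favour: the C2/C3 cis relationship comes from the same kind of closed allylboration transition state as in the chosen plan, so the two are equal on that point. All later steps are known reaction types: arylation of the exocyclic methylene group (for example a Heck reaction with Pd(OAc)2 and then hydrogenation), equilibration at C4 next to the carbonyl group, and reduction of the lactone to the cyclic ether. The C5 carbonyl also offers thermodynamic control of the 3,4-trans relationship. On both counts this alternative is the better one.
- Against it here: C5 arrives as a carbonyl carbon and must be taken down to CH2 in two steps, the second with a Lewis acid and a silane on a compound whose ring A carries a silyloxy group and is therefore prone to epimerise at C2. Ring B needs a separate C–C bond formation. A7 is a stereodefined trisubstituted alkene that takes several steps to make, and its absolute stereocontrol is less developed than for simple allylboronates.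
- Comparison: the skeleton is assembled in three C–C bond-forming events instead of two, the key step is mechanistically safer, and the whole route would be about three to four steps longer with the same late deprotection and esterification.

Key step: step 7

Assumption: the (S)-configured binaphthyl phosphoric acid is taken to direct the allyl unit to the Si face of the aryl aldehyde, by analogy with allyl- and crotylboronates; if the sense is the reverse, the (R)-acid is used and nothing else changes.

## Route

Step 1
Reactants: 1 vanillin (4-hydroxy-3-methoxybenzaldehyde)
Product: 2 4-formyl-2-methoxyphenyl pivalate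
Conditions: PivCl, Et3N, DMAP (cat.), CH2Cl2, 0 °C to rt
Reagents that add atoms: pivaloyl chloride, CC(C)(C)C(Cl)=O
Why: Acylation of a phenol by an acyl chloride under nucleophilic catalysis; the ester raises the electrophilicity of the aldehyde for step 3 and later deactivates ring A in step 7.

Step 2
Reactants: 3 buta-1,3-diene (commercial solution in toluene); 4 bis(pinacolato)diboron
Product: 5 (Z)-1,4-bis(4,4,5,5-tetramethyl-1,3,2-dioxaborolan-2-yl)but-2-ene
Conditions: Pt(PPh3)4 (3 mol %), toluene, 80 °C, sealed vessel
Reagents that add atoms: none
Why: Platinum-catalysed 1,4-diboration of a 1,3-diene: oxidative addition of the B–B bond to zerovalent platinum, insertion of the s-cis diene and reductive elimination from the allyl(boryl)platinum species should give the cis-1,4-adduct, hence the Z alkene.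

Step 3
Reactants: 2 4-formyl-2-methoxyphenyl pivalate; 5 (Z)-1,4-bis(pinacolboryl)but-2-ene
Product: 7 4-[(1S,2S)-1-hydroxy-2-(hydroxymethyl)but-3-en-1-yl]-2-methoxyphenyl pivalate (syn diol), via O-boryl homoallylic boronate 6 (not isolated)
Conditions: (S)-TRIP [(S)-3,3'-bis(2,4,6-triisopropylphenyl)-1,1'-binaphthyl-2,2'-diyl hydrogen phosphate] (5 mol %), 4 Å MS, toluene, −30 °C; then NaBO3·4H2O, THF–H2O (1:1), 0 °C to rt
Reagents that add atoms: sodium perborate tetrahydrate (oxygen of the CH2OH group), O[B-]1(O)OO[B-](O)(O)OO1.[Na+].[Na+].O.O.O.O.O.O
Why: Chiral-phosphoric-acid-catalysed allylboration through a closed chair transition state: the Z geometry places the CH2B group axial and should give the syn relationship (later 2,3-cis), while the acid, hydrogen-bonded to a boronate oxygen and the formyl C–H, selects the aldehyde Si face and sets the (S)-carbinol. The remaining boron is homoallylic and cannot allylate again; perborate then oxidises this primary C–B bond to C–OH.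

Step 4
Reactants: 7 4-[(1S,2S)-1-hydroxy-2-(hydroxymethyl)but-3-en-1-yl]-2-methoxyphenyl pivalate
Product: 8 4-[(1S,2S)-1-hydroxy-2-(pivaloyloxymethyl)but-3-en-1-yl]-2-methoxyphenyl pivalate
Conditions: PivCl (1.1 equiv), pyridine, CH2Cl2, −20 to 0 °C
Reagents that add atoms: pivaloyl chloride, CC(C)(C)C(Cl)=O
Why: Sterically controlled acylation: the bulky acyl chloride should take the primary hydroxyl and leave the hindered secondary benzylic one free for step 7. Any ring A phenol uncovered during the oxidative work-up of step 3 would be re-acylated here with additional PivCl, so both outcomes converge on 8.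

Step 5
Reactants: 9 2-methoxy-4-vinylphenol
Product: 10 tert-butyl(2-methoxy-4-vinylphenoxy)dimethylsilane
Conditions: TBSCl, imidazole, DMF, 0 °C to rt
Reagents that add atoms: tert-butyldimethylsilyl chloride, CC(C)(C)[Si](C)(C)Cl
Why: Imidazole-promoted silylation of a phenol; the silyl ether keeps ring B electron-rich, tolerates the Lewis acid of step 7 at low temperature and is removable by alkoxide in step 8.

Step 6
Reactants: 8 4-[(1S,2S)-1-hydroxy-2-(pivaloyloxymethyl)but-3-en-1-yl]-2-methoxyphenyl pivalate; 10 tert-butyl(2-methoxy-4-vinylphenoxy)dimethylsilane (3 equiv)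
Product: 11 4-[(1S,2S,3E)-4-(4-tert-butyldimethylsilyloxy-3-methoxyphenyl)-1-hydroxy-2-(pivaloyloxymethyl)but-3-en-1-yl]-2-methoxyphenyl pivalate
Conditions: second-generation Grubbs catalyst (H2IMes)(PCy3)Cl2Ru=CHPh (5 mol %), CH2Cl2, 40 °C
Reagents that add atoms: none
Why: Olefin cross-metathesis between a terminal alkene that homodimerises slowly (branched allylic carbon) and an excess of a vinyl arene, driven by loss of ethene; the conjugated 1,2-disubstituted styrene should form as the E isomer under thermodynamic control, and no stereocentre is touched.

Step 7
Reactants: 11 4-[(1S,2S,3E)-4-(4-tert-butyldimethylsilyloxy-3-methoxyphenyl)-1-hydroxy-2-(pivaloyloxymethyl)but-3-en-1-yl]-2-methoxyphenyl pivalate; 12 formaldehyde (as paraformaldehyde)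
Product: 14 4-[(2S,3S,4R)-4-(4-tert-butyldimethylsilyloxy-3-methoxybenzyl)-3-(pivaloyloxymethyl)oxolan-2-yl]-2-methoxyphenyl pivalate, via trimethylsilyl ether 13 (not isolated)
Conditions: Me3SiOTf (1.1 equiv), 2,6-di-tert-butyl-4-methylpyridine (1.5 equiv), CH2Cl2, −78 °C; then (CH2O)n (3 equiv), Et3SiH (3 equiv), Me3SiOTf (1.2 equiv), −78 to −20 °C; NaHCO3 quench
Reagents that add atoms: none
Why: Proposed new method: the alcohol is silylated in the flask to 13, which condenses with Me3SiOTf-activated 12 to the O1=C5H2 oxocarbenium ion with loss of hexamethyldisiloxane; the styrene attacks this ion through its proximal carbon (C4–C5 bond) because the charge is then left on the benzylic carbon, stabilised by the para-silyloxy group of ring B, and Et3SiH reduces that cation to the benzyl CH2; the closest known reaction type is the Prins cyclisation of (E)-4-arylbut-3-en-1-ols with aldehydes, which gives 3-(α-substituted benzyl)oxolanes through the same cation, combined here with silane reduction of a benzylic cation. The oxolane closes in a five-membered mode that is endo with respect to the O1=C5 bond and exo with respect to the C=C bond; the six-membered mode is disfavoured because it would put the charge on a non-benzylic secondary carbon. The new stereocentre C4 is controlled by the existing C3 centre: with the C3–H bond eclipsing the E alkene (least allylic strain), the tether through C2 and O1 can reach only the alkene face anti to the C3 CH2OPiv group, which should give the 3,4-trans (4R) ring; C2 and C3 are carried through unchanged and the benzylic carbon becomes CH2, so no other centre arises. The step needs regioselectivity (secured by the donor-substituted styrene), chemoselectivity of the hydride for the benzylic cation over the oxocarbenium ion (secured by the five-membered cyclisation being faster than bimolecular hydride transfer), and integrity of C2 (secured by the ring A pivalate, which keeps the C2–O1 bond from ionising and disfavours 2-oxonia-Cope rearrangement to an aryl-stabilised oxocarbenium ion). The hindered pyridine keeps the medium aprotic, so that the styrene is not protonated and then reduced or closed onto the hydroxyl.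

Step 8
Reactants: 14 4-[(2S,3S,4R)-4-(4-tert-butyldimethylsilyloxy-3-methoxybenzyl)-3-(pivaloyloxymethyl)oxolan-2-yl]-2-methoxyphenyl pivalate
Product: 15 4-[(2S,3S,4R)-4-(4-hydroxy-3-methoxybenzyl)-3-(hydroxymethyl)oxolan-2-yl]-2-methoxyphenol
Conditions: NaOMe (6 equiv), MeOH–THF (3:1), argon, 50 °C; then aq. NH4Cl to about pH 7
Reagents that add atoms: none
Why: Zemplén-type methanolysis removes both pivalates, and methoxide cleaves the aryl silyl ether at silicon because phenoxide is a good leaving group. No acid is present, so the C2 benzylic ether cannot ionise and the three stereocentres stay as set.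

Step 9
Reactants: 15 4-[(2S,3S,4R)-4-(4-hydroxy-3-methoxybenzyl)-3-(hydroxymethyl)oxolan-2-yl]-2-methoxyphenol; 16 (E)-3-(4-hydroxyphenyl)prop-2-enoic acid (p-coumaric acid, 1.3 equiv)
Product: 17 [(2S,3S,4R)-2-(4-hydroxy-3-methoxyphenyl)-4-(4-hydroxy-3-methoxybenzyl)oxolan-3-yl]methyl (E)-3-(4-hydroxyphenyl)prop-2-enoate (target)
Conditions: PPh3, DIAD, THF, 0 °C to rt
Reagents that add atoms: none
Why: Mitsunobu esterification: the PPh3–DIAD betaine is protonated by the carboxylic acid, the most acidic partner, and the primary alcohol is activated as its alkoxyphosphonium ion and displaced by the carboxylate, so the much less acidic phenols should stay unalkylated. The reaction occurs at a CH2 carbon under neutral conditions, so no stereocentre and not the E alkene of 16 is affected.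

## Compound list

1 | vanillin (4-hydroxy-3-methoxybenzaldehyde) | COc1cc(C=O)ccc1O | starting material
2 | 4-formyl-2-methoxyphenyl pivalate | COc1cc(C=O)ccc1OC(=O)C(C)(C)C | intermediate
3 | buta-1,3-diene | C=CC=C | starting material
4 | bis(pinacolato)diboron | CC1(C)OB(OC1(C)C)B1OC(C)(C)C(C)(C)O1 | starting material
5 | (Z)-1,4-bis(4,4,5,5-tetramethyl-1,3,2-dioxaborolan-2-yl)but-2-ene | CC1(C)OB(C/C=C\CB2OC(C)(C)C(C)(C)O2)OC1(C)C | intermediate
6 | 2-methoxy-4-[(1S,2R)-1-(pinacolboryloxy)-2-(pinacolborylmethyl)but-3-en-1-yl]phenyl pivalate (formed in the flask) | CC1(C)OB(O[C@H](c2ccc(OC(=O)C(C)(C)C)c(OC)c2)[C@H](CB2OC(C)(C)C(C)(C)O2)C=C)OC1(C)C | intermediate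
7 | 4-[(1S,2S)-1-hydroxy-2-(hydroxymethyl)but-3-en-1-yl]-2-methoxyphenyl pivalate | O[C@H](c1ccc(OC(=O)C(C)(C)C)c(OC)c1)[C@H](CO)C=C | intermediate
8 | 4-[(1S,2S)-1-hydroxy-2-(pivaloyloxymethyl)but-3-en-1-yl]-2-methoxyphenyl pivalate | O[C@H](c1ccc(OC(=O)C(C)(C)C)c(OC)c1)[C@H](COC(=O)C(C)(C)C)C=C | intermediate
9 | 2-methoxy-4-vinylphenol | COc1cc(C=C)ccc1O | starting material
10 | tert-butyl(2-methoxy-4-vinylphenoxy)dimethylsilane | COc1cc(C=C)ccc1O[Si](C)(C)C(C)(C)C | intermediate
11 | 4-[(1S,2S,3E)-4-(4-tert-butyldimethylsilyloxy-3-methoxyphenyl)-1-hydroxy-2-(pivaloyloxymethyl)but-3-en-1-yl]-2-methoxyphenyl pivalate | O[C@H](c1ccc(OC(=O)C(C)(C)C)c(OC)c1)[C@H](COC(=O)C(C)(C)C)/C=C/c1ccc(O[Si](C)(C)C(C)(C)C)c(OC)c1 | intermediate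
12 | formaldehyde (used as paraformaldehyde) | C=O | starting material
13 | O-trimethylsilyl ether of 11 (formed in the flask) | C[Si](C)(C)O[C@H](c1ccc(OC(=O)C(C)(C)C)c(OC)c1)[C@H](COC(=O)C(C)(C)C)/C=C/c1ccc(O[Si](C)(C)C(C)(C)C)c(OC)c1 | intermediate
14 | 4-[(2S,3S,4R)-4-(4-tert-butyldimethylsilyloxy-3-methoxybenzyl)-3-(pivaloyloxymethyl)oxolan-2-yl]-2-methoxyphenyl pivalate | COc1cc(C[C@H]2CO[C@H](c3ccc(OC(=O)C(C)(C)C)c(OC)c3)[C@@H]2COC(=O)C(C)(C)C)ccc1O[Si](C)(C)C(C)(C)C | intermediate
15 | 4-[(2S,3S,4R)-4-(4-hydroxy-3-methoxybenzyl)-3-(hydroxymethyl)oxolan-2-yl]-2-methoxyphenol | COc1cc(C[C@H]2CO[C@H](c3ccc(O)c(OC)c3)[C@@H]2CO)ccc1O | intermediate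
16 | (E)-3-(4-hydroxyphenyl)prop-2-enoic acid (p-coumaric acid) | O=C(O)/C=C/c1ccc(O)cc1 | starting material
17 | [(2S,3S,4R)-2-(4-hydroxy-3-methoxyphenyl)-4-(4-hydroxy-3-methoxybenzyl)oxolan-3-yl]methyl (E)-3-(4-hydroxyphenyl)prop-2-enoate | COc1cc(C[C@H]2CO[C@H](c3ccc(O)c(OC)c3)[C@@H]2COC(=O)/C=C/c2ccc(O)cc2)ccc1O | target

## Step count and least certain steps

Total step count: 9. Longest linear sequence: 7 steps (steps 1, 3, 4, 6, 7, 8, 9, from 1 to 17).

**Step 7 (key step, proposed new method).** Most likely to go wrong:
- hydride transfer to the O1=C5 oxocarbenium ion before the ring closes (reductive O-methylation of the alcohol), because silane and alkene compete for the same electrophile;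
- incomplete facial control at C4, because an E alkene exerts only a modest allylic bias;
- scrambling of the C2/C3 relationship by 2-oxonia-Cope rearrangement or ionisation at C2, if the pivalate does not deactivate ring A enough;
- electrophilic substitution of the electron-rich ring B by activated formaldehyde.

Fallback with known reactions, setting out from 11: the Prins cyclisation is run without silane, with (CH2O)n and BF3·OEt2 in CH2Cl2–AcOH at 0 °C. The benzylic cation is then captured by acetate to give 4-[(2S,3S,4R)-4-[acetoxy(4-tert-butyldimethylsilyloxy-3-methoxyphenyl)methyl]-3-(pivaloyloxymethyl)oxolan-2-yl]-2-methoxyphenyl pivalate F1, as a mixture of epimers at the acetoxy carbon, which is of no consequence. In a separate step Et3SiH and BF3·OEt2 in CH2Cl2 at −78 to −20 °C re-ionise this electron-rich benzylic acetate and reduce it, which returns the route at 14. Oxygen-terminated Prins cyclisation of 4-arylbut-3-en-1-ols and ionic deoxygenation of benzylic esters are both established reaction types, and separating them removes the competition between hydride and alkene.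

**Step 3.** Most likely to go wrong: erosion of enantio- or diastereoselectivity in the allyl transfer, because the axial substituent is a bulky CH2B(pin) group and not a methyl group. Partial perhydrolysis of the aryl pivalate during the C–B oxidation is also possible, but step 4 corrects it.

Fallback, setting out from 2 and 5: the allylboration is run without the chiral acid (toluene, rt) to the racemic boronate F2, and NaBO3·4H2O oxidation gives the racemic syn diol F3. The syn relationship still comes from the Z geometry. Pivaloylation as in step 4 gives the racemic mono-pivalate F4. An acylative kinetic resolution follows, with (R)-benzotetramisole (cat.), isobutyric anhydride and i-Pr2NEt in CHCl3 at 0 °C; by analogy with simple 1-arylalkanols this catalyst is expected to acylate the (1R)-carbinol faster. It should convert the unwanted enantiomer into 4-[(1R,2R)-1-(isobutyryloxy)-2-(pivaloyloxymethyl)but-3-en-1-yl]-2-methoxyphenyl pivalate F5 and leave 8, where the route is rejoined.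

**Step 6.** Most likely to go wrong: homodimerisation of 10 outrunning the cross-coupling, because the alkene of 8 is hindered by its branched allylic carbon; and double-bond migration by ruthenium hydride species, which would erase the allylic stereocentre.

Fallback, setting out from 8: a Heck arylation replaces the metathesis. 4-Iodo-2-methoxyphenol is silylated (TBSCl, imidazole) to tert-butyl(4-iodo-2-methoxyphenoxy)dimethylsilane F6. Coupling of F6 with 8 (Pd(OAc)2, P(o-tol)3, Et3N, MeCN, 80 °C) forms the aryl–vinyl bond with β-hydride elimination towards the conjugated E styrene, and returns the route at 11.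

**Step 8.** Most likely to go wrong: incomplete cleavage of the hindered primary pivalate at a temperature that the bis-phenoxide tolerates, and oxidative degradation of the electron-rich phenoxides if air is admitted.

Fallback, setting out from 14: i-Bu2AlH in CH2Cl2 at −78 °C removes both pivalates reductively and gives 4-[(2S,3S,4R)-4-(4-tert-butyldimethylsilyloxy-3-methoxybenzyl)-3-(hydroxymethyl)oxolan-2-yl]-2-methoxyphenol F7. Bu4NF in THF at 0 °C then cleaves the silyl ether and returns the route at 15.

**Step 9.** Most likely to go wrong: O-alkylation of a phenol by the activated primary alcohol (oligomer formation) once the carboxylic acid is consumed locally, because three phenols are present.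

Fallback, setting out from 15:
- the two phenols are acetylated selectively as phenoxides (Ac2O, aq. NaOH, THF, 0 °C) to 4-[(2S,3S,4R)-4-(4-acetoxy-3-methoxybenzyl)-3-(hydroxymethyl)oxolan-2-yl]-2-methoxyphenyl acetate F8;
- the free primary alcohol is esterified with commercial (E)-4-acetoxycinnamic acid (PPh3, DIAD, THF), now with no phenol present, to the triacetate F9;
- the three aryl acetates are removed in the presence of the alkyl cinnamate (NH4OAc, MeOH–H2O, rt), which returns the route at 17.

## Further compounds

F1 | step 7 | 4-[(2S,3S,4R)-4-[acetoxy(4-tert-butyldimethylsilyloxy-3-methoxyphenyl)methyl]-3-(pivaloyloxymethyl)oxolan-2-yl]-2-methoxyphenyl pivalate (epimers at the acetoxy carbon) | COc1cc(C(OC(C)=O)[C@H]2CO[C@H](c3ccc(OC(=O)C(C)(C)C)c(OC)c3)[C@@H]2COC(=O)C(C)(C)C)ccc1O[Si](C)(C)C(C)(C)C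
F2 | step 3 | racemic syn 2-methoxy-4-[1-(pinacolboryloxy)-2-(pinacolborylmethyl)but-3-en-1-yl]phenyl pivalate (both enantiomers) | CC1(C)OB(O[C@H](c2ccc(OC(=O)C(C)(C)C)c(OC)c2)[C@H](CB2OC(C)(C)C(C)(C)O2)C=C)OC1(C)C.CC1(C)OB(O[C@@H](c2ccc(OC(=O)C(C)(C)C)c(OC)c2)[C@@H](CB2OC(C)(C)C(C)(C)O2)C=C)OC1(C)C
F3 | step 3 | racemic syn 4-[1-hydroxy-2-(hydroxymethyl)but-3-en-1-yl]-2-methoxyphenyl pivalate (both enantiomers) | O[C@H](c1ccc(OC(=O)C(C)(C)C)c(OC)c1)[C@H](CO)C=C.O[C@@H](c1ccc(OC(=O)C(C)(C)C)c(OC)c1)[C@@H](CO)C=C
F4 | step 3 | racemic syn 4-[1-hydroxy-2-(pivaloyloxymethyl)but-3-en-1-yl]-2-methoxyphenyl pivalate (both enantiomers) | O[C@H](c1ccc(OC(=O)C(C)(C)C)c(OC)c1)[C@H](COC(=O)C(C)(C)C)C=C.O[C@@H](c1ccc(OC(=O)C(C)(C)C)c(OC)c1)[C@@H](COC(=O)C(C)(C)C)C=C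
F5 | step 3 | 4-[(1R,2R)-1-(isobutyryloxy)-2-(pivaloyloxymethyl)but-3-en-1-yl]-2-methoxyphenyl pivalate | CC(C)C(=O)O[C@@H](c1ccc(OC(=O)C(C)(C)C)c(OC)c1)[C@@H](COC(=O)C(C)(C)C)C=C
F6 | step 6 | tert-butyl(4-iodo-2-methoxyphenoxy)dimethylsilane | COc1cc(I)ccc1O[Si](C)(C)C(C)(C)C
F7 | step 8 | 4-[(2S,3S,4R)-4-(4-tert-butyldimethylsilyloxy-3-methoxybenzyl)-3-(hydroxymethyl)oxolan-2-yl]-2-methoxyphenol | COc1cc(C[C@H]2CO[C@H](c3ccc(O)c(OC)c3)[C@@H]2CO)ccc1O[Si](C)(C)C(C)(C)C
F8 | step 9 | 4-[(2S,3S,4R)-4-(4-acetoxy-3-methoxybenzyl)-3-(hydroxymethyl)oxolan-2-yl]-2-methoxyphenyl acetate | COc1cc(C[C@H]2CO[C@H](c3ccc(OC(C)=O)c(OC)c3)[C@@H]2CO)ccc1OC(C)=O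
F9 | step 9 | [(2S,3S,4R)-2-(4-acetoxy-3-methoxyphenyl)-4-(4-acetoxy-3-methoxybenzyl)oxolan-3-yl]methyl (E)-3-(4-acetoxyphenyl)prop-2-enoate | COc1cc(C[C@H]2CO[C@H](c3ccc(OC(C)=O)c(OC)c3)[C@@H]2COC(=O)/C=C/c2ccc(OC(C)=O)cc2)ccc1OC(C)=O
A1 | alternative 1 | (5R)-5-[(1R,2S,5R)-menthyloxy]furan-2(5H)-one | O=C1C=C[C@H](O[C@@H]2C[C@H](C)CC[C@H]2C(C)C)O1
A2 | alternative 1 | 2-(4-benzyloxy-3-methoxyphenyl)-1,3-dithiane | COc1cc(C2SCCCS2)ccc1OCc1ccccc1
A3 | alternative 1 | all-trans 3-(benzyloxymethyl)-4-[2-(4-benzyloxy-3-methoxyphenyl)-1,3-dithian-2-yl]-5-[(1R,2S,5R)-menthyloxy]oxolan-2-one | COc1cc(C2(SCCCS2)[C@H]2[C@H](O[C@@H]3C[C@H](C)CC[C@H]3C(C)C)OC(=O)[C@@H]2COCc2ccccc2)ccc1OCc1ccccc1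
A4 | alternative 2 | (3R)-5-(4-tert-butyldimethylsilyloxy-3-methoxyphenyl)-3-(4-tert-butyldimethylsilyloxy-3-methoxybenzyl)-2,3-dihydrofuran | COc1cc(C[C@H]2COC(c3ccc(O[Si](C)(C)C(C)(C)C)c(OC)c3)=C2)ccc1O[Si](C)(C)C(C)(C)C
A5 | alternative 2 | 1-(4-tert-butyldimethylsilyloxy-3-methoxyphenyl)-4-(4-tert-butyldimethylsilyloxy-3-methoxybenzyl)-2-oxabicyclo[3.1.0]hexane (cyclopropane anti to the benzyl group) | COc1cc(C[C@H]2CO[C@]3(c4ccc(O[Si](C)(C)C(C)(C)C)c(OC)c4)C[C@H]23)ccc1O[Si](C)(C)C(C)(C)C
A6 | alternative 3 | 4-(tert-butyldimethylsilyloxy)-3-methoxybenzaldehyde | COc1cc(C=O)ccc1O[Si](C)(C)C(C)(C)C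
A7 | alternative 3 | ethyl (2E)-4-(tert-butyldimethylsilyloxy)-2-[(4,4,5,5-tetramethyl-1,3,2-dioxaborolan-2-yl)methyl]but-2-enoate (CH2OSi cis to CH2B) | CCOC(=O)/C(CB1OC(C)(C)C(C)(C)O1)=C/CO[Si](C)(C)C(C)(C)C
A8 | alternative 3 | (4S,5S)-5-(4-tert-butyldimethylsilyloxy-3-methoxyphenyl)-4-(tert-butyldimethylsilyloxymethyl)-3-methyleneoxolan-2-one (cis) | C=C1C(=O)O[C@H](c2ccc(O[Si](C)(C)C(C)(C)C)c(OC)c2)[C@@H]1CO[Si](C)(C)C(C)(C)C
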